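Remark on the chemistry: every ring is numbered as in the target, whatever the systematic name of an intermediate says. C1 carries the benzylic carbon C7, C2 and C3 carry the bromines, C4 and C5 the oxygens, C6 the hydrogen. The two identical rings are called ring A and ring B. Compound numbers refer to the list after the steps.

## Analysis of the target

Target 19 is an achiral, symmetric dibenzyl ether: two identical pentasubstituted benzene rings (ring A and ring B) hang on a C7–O–C7' chain, with no ring fusion and no stereocentre, so the problem is one of substitution pattern and functional-group tolerance. Each ring carries four contiguous heteroatoms, Br at C2 and C3 and OH at C4 and C5, and its only hydrogen at C6. The sensitive groups are the two catechols (oxidised to ortho-quinones by air and base), the aryl bromides (no hydrogenolysis, little room for low-valent metals late in the route) and above all the benzylic C7–O bonds: O4 is para to C1, so each half is a para-hydroxybenzyl ether that can lose its oxygen substituent through a quinone methide in warm protic or basic media. The hard part is the pair of neighbouring bromines: C3 is wedged between C2–Br and C4–O, and electrophilic bromination of a 4,5-dioxygenated benzyl unit reaches C2 and C6 before C3 and oxidises a free catechol on the way. The strategy reads C3–C4–C5 as the three oxygenated carbons of a gallic acid unit: the target differs from a gallyl ether only in that O3 and the hydrogen on the neighbouring C2 are both replaced by bromine. An oxygen leaving group at C3 beside a silyl group at C2 is an aryne precursor, and a C2≡C3 aryne takes up two bromines at exactly these carbons. Because the molecule is symmetric, both rings can go through every operation together and both halves can be cut from one benzylic alcohol.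

## Retrosynthetic reasoning

19 ⇒ 18. The last disconnection cuts the four ketal C–O bonds that tie O4 and O5 of each ring to a diphenylmethylene carbon. Free catechols and a para-hydroxybenzyl ether could not pass through the carbanion and fluoride chemistry that comes before, so unmasking has to be the final event. The forward reaction must hydrolyse two diaryl ketals without ionising C7–O; that calls for cold strong acid with water as the only nucleophile, and rules out heat, alcohols and base.

18 ⇒ 14 + 7. All four C–Br bonds are cut at once: C2–Br and C3–Br of each ring go back to a C2≡C3 aryne, and the aryne to a ring with silicon at C2 and a triflate at C3. Cutting here, and not one bromine at a time, removes every question of positional selectivity in electrophilic substitution, because the halogens enter where the silicon and the triflate sit. Compound 7 serves as the source of electrophilic bromine because, unlike elemental bromine, it does not attack a C–Si bond. The forward reaction needs a fluoride-triggered elimination, addition of bromide at C2 and capture of the C3 carbanion by bromine, on ring A and then on ring B.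

14 ⇒ 12 (through 13) ⇒ 11. The C2–Si and O3–S bonds are cut next. Silicon is delivered to C2 from O3 by a 1,3 O→C shift once the C2 bromine of 12 has been exchanged for lithium, and the phenoxide 13 set free is triflated. The gallate oxygen O3 thus does three jobs: it directs a bromine to C2, carries the silicon there, and leaves as the nucleofuge. Silylation of the two phenols of 11 gives 12.

11 ⇒ 10 ⇒ 6 + 8. One of the two equivalent C7–O bonds is cut, a Williamson disconnection into the benzylic alcohol 6 (as its alkoxide 9) and the benzylic bromide 8, which is itself made from 6. The ether is built before silicon and triflate are in place, because a benzylic alkoxide next to C2–Si and C3–OTf would set off the aryne by silyl transfer. O3 has to be masked during alkoxide chemistry; an allyl ether is chosen because it leaves from 10 under neutral palladium catalysis, which spares the ketals, the aryl bromides and the dibenzyl ether.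

8 ⇒ 6 ⇒ 5 ⇒ 4. These are functional-group changes on one ring: the benzylic bromide comes from the alcohol, the alcohol from the methyl ester by hydride reduction, and the allyl ether from the free O3 phenol of 4.

4 ⇒ 3 ⇒ 1 + 2. The C2–Br bond is cut back to the phenol 3, where the free O3–H steers bromine to its ortho position. The ketal carbon from 2 bridges two neighbouring oxygens of the symmetric ester 1; whichever pair it takes, the same compound results, so one step distinguishes O3 from O4 and O5.

## Alternatives that were turned down

Alternative 1: The disconnection cuts C3–C4 and C5–C6 of both rings. In the forward sense the acyclic bis-diene A2 would undergo a twofold Diels–Alder reaction with two molecules of the dienophile A3, and hydrolysis and tautomerisation of the adducts would give the bis-catechol A1. In its favour, both catechols arise in one pot without phenol protection or organometallic reagents. It also ends at a free polyphenol, so the acidic unmasking that endangers C7–O in the chosen route never occurs; on that point it is stronger. Against it, A1 has hydrogen at C2 and C3. Four bromines must then be placed on a free catechol benzyl ether, where C2 and C6 react before the crowded C3, the oxidant turns catechols into quinones, and the acid set free attacks a para-hydroxybenzyl ether. The ring construction also spends the key step on a 3,4-dihydroxybenzyl pattern that cheap aromatic feedstocks already provide, and A3 is a sluggish dienophile that needs temperatures at which a 2-substituted diene such as A2 polymerises. The chosen strategy is longer up to its key step but places the halogens by construction.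

Alternative 2: The disconnection cuts both C1–C7 bonds. The aryl iodide A5 would be turned into its Grignard reagent by iodine–magnesium exchange, and two equivalents would displace both chlorides of A6 to give the silyl-protected bis-ether A4. This is the most convergent plan. Its key step is a well-established reaction type, so it carries less risk there than the aryne dibromination, and the silyl ethers would leave with buffered fluoride, which is gentler on C7–O than acid; on both points it is stronger. Against it, A6 is a volatile and potent carcinogen, and the Grignard reagent from A5 has bromine ortho to magnesium, so it can collapse to an aryne on warming while the second displacement is still under way. The main objection is that the central problem is only moved: A5 already contains the two neighbouring bromines next to an oxygen, and bromination of simple catechol derivatives gives the 4,5- and not the 3,4-dibromide. The chosen strategy gives every substituent a defined origin in 1 and needs no regulated reagent.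

Alternative 3: The disconnection cuts C1–C2 and C2–C3, so that C2 comes from the one-carbon nucleophile A9. The anion of A9 would add to each pyranone ring of the bis-ether A8; ring opening and nitro-aldol reclosure would give the bis(nitrophenol) A7. In its favour, the raw material is a cheap fermentation product, both benzene rings are built with O4 and O5 already differentiated, and no low-temperature organometallic step is needed; on cost and scalability of the early steps it is stronger. Against it, A7 carries a nitro group at C2 and hydrogen at C3. Each ring then needs reduction in the presence of allyl ethers, diazotisation of a para-aminophenol (which tends to give a diazoquinone and is a poor substrate for a Sandmeyer reaction), bromide delivery, a separate bromination at C3 in competition with C6, and deallylation. That is at least four twofold operations after the key step, and the strongly basic key step acts on a substrate whose C7–O bond is activated by the pyranone carbonyl. The chosen strategy is of similar overall length but installs both halogens of a ring in one operation.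

Key step: step 10

## Route

Step 1
Reactants: 1 methyl gallate (methyl 3,4,5-trihydroxybenzoate); 2 dichlorodiphenylmethane
Product: 3 methyl 7-hydroxy-2,2-diphenyl-1,3-benzodioxole-5-carboxylate
Conditions: K2CO3, MeCN, rt
Reagents that add atoms: none
Why: Twofold O-alkylation of a catechol pair by a geminal dichloride (ketalisation); 1 is symmetric, so bridging either pair of neighbouring oxygens gives the same five-membered ketal and leaves exactly one phenol, O3, free.

Step 2
Reactants: 3 methyl 7-hydroxy-2,2-diphenyl-1,3-benzodioxole-5-carboxylate
Product: 4 methyl 6-bromo-7-hydroxy-2,2-diphenyl-1,3-benzodioxole-5-carboxylate (bromine at C2, ortho to the free O3–H)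
Conditions: NBS (1.0 equiv), i-Pr2NH (cat.), CH2Cl2, 0 °C
Reagents that add atoms: N-bromosuccinimide, O=C1CCC(=O)N1Br
Why: Amine-mediated ortho-bromination of a phenol; C2 (ortho to O3, para to O5) and C6 (para to O3, ortho to O5) are electronically alike, so delivery of bromine by the N-bromoamine hydrogen-bonded to O3–H should decide for C2.

Step 3
Reactants: 4 methyl 6-bromo-7-hydroxy-2,2-diphenyl-1,3-benzodioxole-5-carboxylate
Product: 5 methyl 7-(allyloxy)-6-bromo-2,2-diphenyl-1,3-benzodioxole-5-carboxylate
Conditions: allyl bromide, K2CO3, DMF, rt
Reagents that add atoms: allyl bromide, C=CCBr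
Why: Williamson O-alkylation of the phenoxide; the allyl ether withstands hydride, Appel and alkoxide conditions and can later be removed under neutral palladium catalysis.

Step 4
Reactants: 5 methyl 7-(allyloxy)-6-bromo-2,2-diphenyl-1,3-benzodioxole-5-carboxylate
Product: 6 [7-(allyloxy)-6-bromo-2,2-diphenyl-1,3-benzodioxol-5-yl]methanol
Conditions: i-Bu2AlH, CH2Cl2, −78 → 0 °C; aq. potassium sodium tartrate
Reagents that add atoms: none
Why: Hydride reduction of the ester to the primary alcohol; i-Bu2AlH at low temperature leaves the aryl bromide, the allyl ether and the diaryl ketal untouched.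

Step 5
Reactants: 6 [7-(allyloxy)-6-bromo-2,2-diphenyl-1,3-benzodioxol-5-yl]methanol; 7 carbon tetrabromide
Product: 8 7-(allyloxy)-6-bromo-5-(bromomethyl)-2,2-diphenyl-1,3-benzodioxole
Conditions: PPh3, CBr4, CH2Cl2, 0 °C
Reagents that add atoms: none
Why: Appel reaction; the neutral conditions convert the benzylic alcohol into the bromide without acid that could touch the ketal.

Step 6
Reactants: 6 [7-(allyloxy)-6-bromo-2,2-diphenyl-1,3-benzodioxol-5-yl]methanol; 8 7-(allyloxy)-6-bromo-5-(bromomethyl)-2,2-diphenyl-1,3-benzodioxole
Product: 10 bis{[7-(allyloxy)-6-bromo-2,2-diphenyl-1,3-benzodioxol-5-yl]methyl} ether, via sodium benzylic alkoxide 9 (not isolated)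
Conditions: NaH, THF–DMF, 0 °C; then 8, Bu4NI (cat.), 0 °C → rt
Reagents that add atoms: none
Why: Williamson ether synthesis between a primary benzylic alkoxide and a primary benzylic bromide, where elimination is impossible; with O3 allylated there is no competing phenoxide.

Step 7
Reactants: 10 bis{[7-(allyloxy)-6-bromo-2,2-diphenyl-1,3-benzodioxol-5-yl]methyl} ether
Product: 11 bis[(6-bromo-7-hydroxy-2,2-diphenyl-1,3-benzodioxol-5-yl)methyl] ether
Conditions: Pd(PPh3)4 (cat.), morpholine, THF, rt
Reagents that add atoms: none
Why: Tsuji–Trost deallylation with morpholine as allyl acceptor; at room temperature, ionisation of the allyl aryl ether should be much faster than insertion of palladium into the doubly ortho-substituted, electron-rich C2–Br bonds.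

Step 8
Reactants: 11 bis[(6-bromo-7-hydroxy-2,2-diphenyl-1,3-benzodioxol-5-yl)methyl] ether
Product: 12 bis{[6-bromo-2,2-diphenyl-7-(trimethylsilyloxy)-1,3-benzodioxol-5-yl]methyl} ether
Conditions: (Me3Si)2NH, THF, 65 °C; volatiles removed
Reagents that add atoms: hexamethyldisilazane, C[Si](C)(C)N[Si](C)(C)C
Why: O-silylation of both phenols with ammonia as the only by-product, so the moisture-sensitive silyl ethers can be used without purification.

Step 9
Reactants: 12 bis{[6-bromo-2,2-diphenyl-7-(trimethylsilyloxy)-1,3-benzodioxol-5-yl]methyl} ether
Product: 14 bis{[2,2-diphenyl-7-(trifluoromethanesulfonyloxy)-6-(trimethylsilyl)-1,3-benzodioxol-5-yl]methyl} ether, via dilithium bis(2-silylphenoxide) 13 (not isolated)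
Conditions: n-BuLi (2.2 equiv), THF, −78 °C; then Tf2O, −78 → 0 °C
Reagents that add atoms: trifluoromethanesulfonic anhydride, O=S(=O)(OS(=O)(=O)C(F)(F)F)C(F)(F)F
Why: Bromine–lithium exchange at C2 followed by retro-Brook rearrangement (1,3 shift of SiMe3 from O3 to C2), then O-triflation of the lithium phenoxide; exchange and intramolecular silyl transfer at −78 °C should outrun deprotonation of the benzylic ether.

Step 10
Reactants: 14 bis{[2,2-diphenyl-7-(trifluoromethanesulfonyloxy)-6-(trimethylsilyl)-1,3-benzodioxol-5-yl]methyl} ether; 7 carbon tetrabromide
Product: 18 bis[(6,7-dibromo-2,2-diphenyl-1,3-benzodioxol-5-yl)methyl] ether, via ring A aryne 15 (not isolated), via half-brominated silyl triflate 16 (not isolated), via ring B aryne 17 (not isolated)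
Conditions: CsF, Bu4NBr (2 equiv per ring), CBr4 (excess), DME, 4 Å MS, rt
Reagents that add atoms: tetrabutylammonium bromide, CCCC[N+](CCCC)(CCCC)CCCC.[Br-]
Why: Proposed new method: fluoride attacks the silicon at C2 of one ring and the developing C2 carbanion expels the C3 triflate, giving the C2≡C3 aryne 15. Bromide adds at C2, the aryne carbon remote from O4, so that the carbanion sits at C3 where the C4–O bond stabilises it inductively; this aryl anion takes Br+ from CBr4 to give 16, and the same sequence on ring B through 17 gives 18. The tribromomethanide left behind sheds bromide, which re-enters the cycle, and the dibromocarbene should end as tetrabromoethene. The closest known reaction type is the fluoride-triggered vicinal diiodination of arynes from ortho-silylaryl triflates with I2, and further back the capture of benzyne by Br2; new here are the bromide/CBr4 pair and the twofold run on one molecule. No ring closes and no stereocentre forms, and because both new substituents are bromine the sense of addition cannot give an isomer. The step needs chemoselectivity: bromine transfer to the aryl anion must beat protonation, and bromide must beat tribromomethanide and fluoride in adding to the aryne. This is secured by a dry ether solvent without acidic C–H, sparingly soluble CsF, a full equivalent of soluble bromide per ring and excess CBr4, which unlike Br2 does not ipso-brominate the C–Si bond before the aryne forms.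

Step 11
Reactants: 18 bis[(6,7-dibromo-2,2-diphenyl-1,3-benzodioxol-5-yl)methyl] ether
Product: 19 bis(2,3-dibromo-4,5-dihydroxybenzyl) ether
Conditions: TFA–H2O–CH2Cl2, 0 °C → rt; concentrated cold, no basic wash, argon
Reagents that add atoms: none
Why: Acid hydrolysis of the diaryl ketals through a diphenyl(aryloxy)carbenium ion, which should form far more readily than a benzylic cation at C7 flanked by the bromines at C2 and C3. Cold strong acid with water as the only nucleophile is used because heat, alcohols and base open the quinone methide pathway at C7.

## Compound list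

1 | methyl gallate (methyl 3,4,5-trihydroxybenzoate) | COC(=O)c1cc(O)c(O)c(O)c1 | starting material
2 | dichlorodiphenylmethane | ClC(Cl)(c1ccccc1)c1ccccc1 | starting material
3 | methyl 7-hydroxy-2,2-diphenyl-1,3-benzodioxole-5-carboxylate | COC(=O)c1cc(O)c2OC(c3ccccc3)(c3ccccc3)Oc2c1 | intermediate
4 | methyl 6-bromo-7-hydroxy-2,2-diphenyl-1,3-benzodioxole-5-carboxylate | COC(=O)c1cc2OC(c3ccccc3)(c3ccccc3)Oc2c(O)c1Br | intermediate
5 | methyl 7-(allyloxy)-6-bromo-2,2-diphenyl-1,3-benzodioxole-5-carboxylate | COC(=O)c1cc2OC(c3ccccc3)(c3ccccc3)Oc2c(OCC=C)c1Br | intermediate
6 | [7-(allyloxy)-6-bromo-2,2-diphenyl-1,3-benzodioxol-5-yl]methanol | OCc1cc2OC(c3ccccc3)(c3ccccc3)Oc2c(OCC=C)c1Br | intermediate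
7 | carbon tetrabromide | BrC(Br)(Br)Br | starting material
8 | 7-(allyloxy)-6-bromo-5-(bromomethyl)-2,2-diphenyl-1,3-benzodioxole | BrCc1cc2OC(c3ccccc3)(c3ccccc3)Oc2c(OCC=C)c1Br | intermediate
9 | sodium [7-(allyloxy)-6-bromo-2,2-diphenyl-1,3-benzodioxol-5-yl]methanolate (not isolated) | [Na+].[O-]Cc1cc2OC(c3ccccc3)(c3ccccc3)Oc2c(OCC=C)c1Br | intermediate
10 | bis{[7-(allyloxy)-6-bromo-2,2-diphenyl-1,3-benzodioxol-5-yl]methyl} ether | Brc1c(OCC=C)c2OC(c3ccccc3)(c3ccccc3)Oc2cc1COCc1cc2OC(c3ccccc3)(c3ccccc3)Oc2c(OCC=C)c1Br | intermediate
11 | bis[(6-bromo-7-hydroxy-2,2-diphenyl-1,3-benzodioxol-5-yl)methyl] ether | Brc1c(O)c2OC(c3ccccc3)(c3ccccc3)Oc2cc1COCc1cc2OC(c3ccccc3)(c3ccccc3)Oc2c(O)c1Br | intermediate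
12 | bis{[6-bromo-2,2-diphenyl-7-(trimethylsilyloxy)-1,3-benzodioxol-5-yl]methyl} ether | Brc1c(O[Si](C)(C)C)c2OC(c3ccccc3)(c3ccccc3)Oc2cc1COCc1cc2OC(c3ccccc3)(c3ccccc3)Oc2c(O[Si](C)(C)C)c1Br | intermediate
13 | dilithium salt of bis{[7-hydroxy-2,2-diphenyl-6-(trimethylsilyl)-1,3-benzodioxol-5-yl]methyl} ether (both phenols as lithium phenoxides; not isolated) | [Li+].[Li+].C[Si](C)(C)c1c([O-])c2OC(c3ccccc3)(c3ccccc3)Oc2cc1COCc1cc2OC(c3ccccc3)(c3ccccc3)Oc2c([O-])c1[Si](C)(C)C | intermediate
14 | bis{[2,2-diphenyl-7-(trifluoromethanesulfonyloxy)-6-(trimethylsilyl)-1,3-benzodioxol-5-yl]methyl} ether (SiMe3 at C2, OTf at C3 of each ring) | C[Si](C)(C)c1c(OS(=O)(=O)C(F)(F)F)c2OC(c3ccccc3)(c3ccccc3)Oc2cc1COCc1cc2OC(c3ccccc3)(c3ccccc3)Oc2c(OS(=O)(=O)C(F)(F)F)c1[Si](C)(C)C | intermediate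
15 | mono-aryne: ring A is the C2≡C3 aryne (6,7-didehydro-2,2-diphenyl-1,3-benzodioxol-5-yl)methyl unit, ring B still carries SiMe3 at C2 and OTf at C3 (not isolated) | C[Si](C)(C)c1c(OS(=O)(=O)C(F)(F)F)c2OC(c3ccccc3)(c3ccccc3)Oc2cc1COCC1=CC2=C(C#C1)OC(c3ccccc3)(c3ccccc3)O2 | intermediate
16 | (6,7-dibromo-2,2-diphenyl-1,3-benzodioxol-5-yl)methyl [2,2-diphenyl-7-(trifluoromethanesulfonyloxy)-6-(trimethylsilyl)-1,3-benzodioxol-5-yl]methyl ether (not isolated) | C[Si](C)(C)c1c(OS(=O)(=O)C(F)(F)F)c2OC(c3ccccc3)(c3ccccc3)Oc2cc1COCc1cc2OC(c3ccccc3)(c3ccccc3)Oc2c(Br)c1Br | intermediate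
17 | mono-aryne: ring A is the 2,3-dibromide, ring B is the C2≡C3 aryne (not isolated) | Brc1c(Br)c2OC(c3ccccc3)(c3ccccc3)Oc2cc1COCC1=CC2=C(C#C1)OC(c3ccccc3)(c3ccccc3)O2 | intermediate
18 | bis[(6,7-dibromo-2,2-diphenyl-1,3-benzodioxol-5-yl)methyl] ether | Brc1c(Br)c2OC(c3ccccc3)(c3ccccc3)Oc2cc1COCc1cc2OC(c3ccccc3)(c3ccccc3)Oc2c(Br)c1Br | intermediate
19 | bis(2,3-dibromo-4,5-dihydroxybenzyl) ether | Oc1cc(COCc2cc(O)c(O)c(Br)c2Br)c(Br)c(Br)c1O | target

## Step count and risk

Total: 11 steps. Longest linear sequence: 11 steps (1 to 19; step 5 branches from 6 and rejoins in step 6).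

Step 10 (key step, proposed new method). The most likely failures are protonation of the C3 aryl anion before bromine transfer (net hydrobromination), capture of the aryne by tribromomethanide or fluoride instead of bromide, and side reactions of the dibromocarbene that the bromine donor leaves behind; each is doubled because two rings must react. The fallback uses known reactions and sets out from 14. Ipso-bromodesilylation of both C2–Si bonds (Br2, CH2Cl2, −78 → 0 °C) should give bis{[6-bromo-2,2-diphenyl-7-(trifluoromethanesulfonyloxy)-1,3-benzodioxol-5-yl]methyl} ether F1. Ruthenium-catalysed exchange of aryl triflate for bromide (LiBr, catalytic [Cp*Ru(MeCN)3]OTf, 1,3-dimethyl-2-imidazolidinone, 100 °C) then converts both C3–OTf groups into C3–Br, and the route is rejoined at 18.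

Step 9. The aryllithium or excess n-BuLi may deprotonate a benzylic position of the dibenzyl ether (followed by Wittig rearrangement), n-BuLi may attack the O–Si bond, or exchange may stall after the first ring. The fallback sets out from 10 and replaces the silyl migration by external trapping while O3 is still allylated. t-BuLi is added to 10 and Me3SiCl in THF–Et2O at −100 °C, so that each aryllithium is silylated as it forms, giving bis{[7-(allyloxy)-2,2-diphenyl-6-(trimethylsilyl)-1,3-benzodioxol-5-yl]methyl} ether F2. Deallylation (Pd(PPh3)4, morpholine) gives bis{[7-hydroxy-2,2-diphenyl-6-(trimethylsilyl)-1,3-benzodioxol-5-yl]methyl} ether F3, and triflation (Tf2O, pyridine, CH2Cl2, 0 °C) rejoins the route at 14.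

Step 2. Positional selectivity may be poor, because C6 is activated to the same degree as C2, and a second bromination can follow. The fallback sets out from 3 and replaces electrophilic substitution by directed metalation. The phenol is converted into methyl 7-(tert-butoxycarbonyloxy)-2,2-diphenyl-1,3-benzodioxole-5-carboxylate F4 (Boc2O, cat. DMAP). Magnesiation with TMPMgCl·LiCl (THF, 0 °C) should occur at C2, the only position flanked by two coordinating carbonyl groups, and BrCCl2CCl2Br then gives methyl 6-bromo-7-(tert-butoxycarbonyloxy)-2,2-diphenyl-1,3-benzodioxole-5-carboxylate F5. Methanolysis of the carbonate (K2CO3, MeOH, rt) rejoins the route at 4.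

Step 11. The benzylic ether may be lost by acid-promoted ionisation at C7, or through the quinone methide if the medium turns neutral or basic while warm; the ketals on the electron-poor rings may also hydrolyse slowly, which lengthens exposure. The fallback sets out from 18 and accepts the cleavage. Hydrolysis is driven to completion (TFA–H2O, 40 °C) so that all material converges on 2,3-dibromo-4,5-dihydroxybenzyl alcohol F6. Acid-catalysed dehydrative self-etherification of this para-hydroxybenzylic alcohol (concentrated solution in dioxane, 4 Å molecular sieves, cat. TsOH, 40 °C), the reverse of the solvolysis, rebuilds the C7–O–C7' link and arrives at 19.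

## Further compounds

F1 | step 10 | bis{[6-bromo-2,2-diphenyl-7-(trifluoromethanesulfonyloxy)-1,3-benzodioxol-5-yl]methyl} ether | Brc1c(OS(=O)(=O)C(F)(F)F)c2OC(c3ccccc3)(c3ccccc3)Oc2cc1COCc1cc2OC(c3ccccc3)(c3ccccc3)Oc2c(OS(=O)(=O)C(F)(F)F)c1Br
F2 | step 9 | bis{[7-(allyloxy)-2,2-diphenyl-6-(trimethylsilyl)-1,3-benzodioxol-5-yl]methyl} ether | C[Si](C)(C)c1c(OCC=C)c2OC(c3ccccc3)(c3ccccc3)Oc2cc1COCc1cc2OC(c3ccccc3)(c3ccccc3)Oc2c(OCC=C)c1[Si](C)(C)C
F3 | step 9 | bis{[7-hydroxy-2,2-diphenyl-6-(trimethylsilyl)-1,3-benzodioxol-5-yl]methyl} ether | C[Si](C)(C)c1c(O)c2OC(c3ccccc3)(c3ccccc3)Oc2cc1COCc1cc2OC(c3ccccc3)(c3ccccc3)Oc2c(O)c1[Si](C)(C)C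
F4 | step 2 | methyl 7-(tert-butoxycarbonyloxy)-2,2-diphenyl-1,3-benzodioxole-5-carboxylate | COC(=O)c1cc(OC(=O)OC(C)(C)C)c2OC(c3ccccc3)(c3ccccc3)Oc2c1
F5 | step 2 | methyl 6-bromo-7-(tert-butoxycarbonyloxy)-2,2-diphenyl-1,3-benzodioxole-5-carboxylate | COC(=O)c1cc2OC(c3ccccc3)(c3ccccc3)Oc2c(OC(=O)OC(C)(C)C)c1Br
F6 | step 11 | 2,3-dibromo-4,5-dihydroxybenzyl alcohol | OCc1cc(O)c(O)c(Br)c1Br
A1 | alternative 1 | bis(3,4-dihydroxybenzyl) ether | Oc1ccc(COCc2ccc(O)c(O)c2)cc1O
A2 | alternative 1 | bis(2-methylenebut-3-en-1-yl) ether | C=CC(=C)COCC(=C)C=C
A3 | alternative 1 | 4,5-dichloro-1,3-dioxol-2-one | O=C1OC(Cl)=C(Cl)O1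
A4 | alternative 2 | bis[2,3-dibromo-4,5-bis(tert-butyldimethylsilyloxy)benzyl] ether | CC(C)(C)[Si](C)(C)Oc1cc(COCc2cc(O[Si](C)(C)C(C)(C)C)c(O[Si](C)(C)C(C)(C)C)c(Br)c2Br)c(Br)c(Br)c1O[Si](C)(C)C(C)(C)C
A5 | alternative 2 | 3,4-dibromo-5-iodo-1,2-bis(tert-butyldimethylsilyloxy)benzene | Ic1cc(O[Si](C)(C)C(C)(C)C)c(O[Si](C)(C)C(C)(C)C)c(Br)c1Br
A6 | alternative 2 | bis(chloromethyl) ether | ClCOCCl
A7 | alternative 3 | bis(4-allyloxy-5-hydroxy-2-nitrobenzyl) ether | C=CCOc1cc([N+](=O)[O-])c(COCc2cc(O)c(OCC=C)cc2[N+](=O)[O-])cc1O
A8 | alternative 3 | bis{[5-(allyloxy)-4-oxo-4H-pyran-2-yl]methyl} ether | C=CCOc1coc(COCc2cc(=O)c(OCC=C)co2)cc1=O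
A9 | alternative 3 | nitromethane | C[N+](=O)[O-]
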